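## The problem

Compound 29 is a germacranolide in which a ten-membered carbocycle (C1–C10) is fused at C6–C7 to a butenolide whose C7=C11 double bond lies inside the lactone, so sp2 C7 carries both the lactone carbinol C6 and the acyloxy carbinol C8. There are four stereocentres, C8 (R), C6 (R) and the cis-4,5-epoxide (4S,5R); O6 and O8 are syn across C7, and the cis epoxide can only arise from a Z C4=C5 olefin. C8 can be taken from the chiral pool, but it is separated from C6 by a planar carbon and cannot be trusted to control it, so C6 needs reagent control. Once both are set, allylic strain on either side of C7 (H6 turned toward C3, H8 toward C13) should place O8 over the face of C4=C5 that bears the epoxide oxygen, so a free C8 hydroxyl can direct the epoxidation. The α-methylene ketone (C10=C14 beside C1), the methacrylate, the allylic C13 acetate and the trisubstituted epoxide are electrophilic or acid-labile, and the C6 hydrogen is allylic and γ to the lactone carbonyl. These groups call for late, mild functionalisation and no strong base once the butenolide exists. The feature that opens the ring-forming disconnection is that C3, the β-carbon of the C1 ketone, is bonded to olefinic C4, so C1–C3 can be stored as a cyclopropanol whose ring-opened homoenolate is joined to a Z-alkenyl iodide at C4.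

## Retrosynthesis

**End game (29 back to 22).** The C10=C14 π bond is traced to the C14 alcohol 27 (via mesylate 28), which comes from PMB ether 26. The C8 ester is traced to alcohol 25 and the epoxide C–O bonds to the Z-olefin 24. Olefin 24 comes from diol 23 and the bis-silyl macrocycle 22. The enone is made last because it is the strongest electrophile. The epoxide is made while O8 is a free hydroxyl; with O8 silylated or acylated a reagent would be pushed to the opposite face. The forward steps must distinguish a primary from a secondary alcohol and epoxidise only the electron-rich olefin.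

**Ring closure (22 back to 21).** The C3–C4 bond is cut, giving the cyclopropanol/Z-alkenyl iodide 21. Closing C5–C6 by alkenyl-metal addition would create C6 in the macrocyclisation without control. Metathesis across C4=C5 would have to form a trisubstituted Z-olefin in a ten-membered ring. The C3–C4 cut creates no stereocentre, leaves every oxygen in place and uses the butenolide to hold the two chain ends cis. The forward step needs sp3–sp2 reductive elimination to beat β-hydride elimination, and the Z geometry and C6 must survive.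

**Butenolide and iodoalkene (21 back to 17).** The lactone C–O bond and the C6–H bond are cut to iodoenone 18 (via 19 and 20). The C4–I and C5–H bonds are cut to ynone 17. An olefination of a C5 aldehyde on the finished butenolide was set aside, because that aldehyde is α to the lactone oxygen and vinylogously acidic. Hydroalumination–iodination of a propargylic alcohol was set aside because it is incompatible with the ester. Anti hydroiodination of the ynone gives the Z-iodide, and reagent-controlled ketone reduction then sets C6 and triggers lactonisation.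

**Tetrasubstituted alkene (17 back to 15, 16 and CO).** The C6–C7 and C5–C6 bonds are cut at the ketone carbon, leading to enol triflate 15, propynylstannane 16 and carbon monoxide. The alkene geometry (C6 cis to C12) is fixed at the enol triflate stage by chelation, which an intermolecular olefination of a C7 ketone would not guarantee.

**C7–C11 bond (15 back to 10 and 12).** Triflate 15 comes from β-keto ester 14 and aldol 13, made from aldehyde 10 and ester 12 (from 11). Ester 12 brings C11, C12 and the C13 oxygen in one piece, so no later hydroxymethylation of a β-substituted butenolide is needed.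

**Cyclopropanol fragment (10 back to 1).** Aldehyde 10 comes from silyl ether 9 and diol 7. The C1–C2 and C1–C3 bonds are cut by a Kulinkovich transform to lactone 6. The C10–C14 bond is cut to lactone 2 and chloromethyl ether 5 (from 3 via 4). Lactone 2 is the silyl ether of the commercially available lactone 1, which supplies C8. Using a lactone rather than an acyclic ester releases the C8 hydroxyl in the cyclopropanation and sets C10 trans to C8 in the alkylation.

## Roads not taken

**Alternative 1:** The lactone C6–O bond and a C5–I bond are cut, giving the macrocyclic Z,Z-dienoic acid A2. In the forward step, iodonium formation on C5=C6 and 5-exo attack of the carboxylate give iodolactone A1; the C4 alkoxide then displaces iodide to close the epoxide.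

- Merit: anti addition followed by inversion relays the C5/C6 and epoxide configuration by mechanism. This is better than the chosen plan, whose epoxide face rests on a conformational argument for a directed epoxidation.
- Weak points: A2 already contains the ten-membered ring, the Z,Z-diene and the tertiary C4 carbinol, so the hardest problems are only moved. The dienoic acid is electron-poor, 6-endo attack and attack by the C4 hydroxyl compete, and the iodonium face is governed by remote centres.
- Comparison: the chosen plan offers a ring closure that is itself the key step and a convergent assembly, at the price of one unprecedented step.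

**Alternative 2:** The C8–C9 bond is cut by an oxy-Cope transform to the limonene-derived cyclohexenol A4. Its potassium alkoxide rearranges to cyclodecadienone A3.

- Merit: this is the best-precedented entry to cyclodecadienones, needs no high dilution and starts from a cheap terpene. In ring construction it is better than the chosen plan.
- Weak points: A3 lacks nearly all of the target's functionality. The C1 ketone, C10 methylene, C8 oxygen (from silicon), the three-carbon butenolide with its C13 acetate and the epoxide would each have to be installed on a flexible medium ring, with well over ten redox and functional-group steps. The absolute configuration rests on chirality transfer through the rearrangement.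
- Comparison: the chosen plan has every oxygen in place before the ring is closed.

**Alternative 3:** The C6–C7 bond is cut by a [2,3]-Wittig transform to the thirteen-membered propargylic allylic ether A6. Lithiation at C6 contracts the ring to cyclodecynol A5.

- Merit: ring contraction of macrocyclic ethers is known chemistry, and the step sets the C6 carbinol, so its precedent is stronger than that of the chosen key step.
- Weak points: the C7 centre made in the step is destroyed when C7 becomes sp2. The C11=C13 methylene and C12 ether of A5 must be reworked into the C7=C11 butenolide with a C13 acetate. The alkyne must be turned into a methyl-bearing Z-olefin. A6 needs a macrocyclisation of its own.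
- Comparison: the chosen plan delivers the complete butenolide and the correct trisubstituted olefin directly from the ring closure.

Key step: step 15

Remark: locants C1–C15 are those of the germacrane skeleton of 29 and are used for all intermediates.
Remark: the C10 configuration set in step 4 lasts only until C10 becomes sp2 in step 21; structures show the configuration expected from the alkylation, and any erosion is without consequence.

## Route

Step 1
Reactants: 1 (R)-5-(hydroxymethyl)dihydrofuran-2(3H)-one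
Product: 2 (R)-5-{[(triethylsilyl)oxy]methyl}dihydrofuran-2(3H)-one
Conditions: TESCl, imidazole, CH2Cl2, 0 °C
Reagents that add atoms: chlorotriethylsilane, CC[Si](Cl)(CC)CC
Why: Imidazole-promoted silylation of the primary alcohol; the triethylsilyl ether survives enolate chemistry and is the silyl ether that Swern conditions later convert directly into the aldehyde.

Step 2
Reactants: 3 4-methoxybenzyl alcohol
Product: 4 4-methoxybenzyl (methylsulfanyl)methyl ether
Conditions: NaH, ClCH2SMe, NaI (cat.), DME, 0 °C to rt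
Reagents that add atoms: chloromethyl methyl sulfide, CSCCl
Why: Williamson etherification of the sodium alkoxide gives the methylthiomethyl ether, the stable precursor of the chloromethyl ether.

Step 3
Reactants: 4 4-methoxybenzyl (methylsulfanyl)methyl ether
Product: 5 4-methoxybenzyl chloromethyl ether
Conditions: SO2Cl2, CH2Cl2, −78 °C; volatiles removed, used at once
Reagents that add atoms: sulfuryl chloride, ClS(Cl)(=O)=O
Why: Chlorinolysis of the O,S-acetal (sulfonium formation, loss of methanesulfenyl chloride) gives the chloromethyl ether, which is used crude because it hydrolyses readily.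

Step 4
Reactants: 2 (R)-5-{[(triethylsilyl)oxy]methyl}dihydrofuran-2(3H)-one; 5 4-methoxybenzyl chloromethyl ether
Product: 6 (3R,5R)-3-{[(4-methoxybenzyl)oxy]methyl}-5-{[(triethylsilyl)oxy]methyl}dihydrofuran-2(3H)-one (3,5-trans)
Conditions: LiN(i-Pr)2, THF, −78 °C; then 5, −78 to −40 °C
Reagents that add atoms: none
Why: Alkylation of the lactone lithium enolate with an alkoxymethyl chloride; the electrophile approaches the enolate face opposite the C5 substituent, which sets C10 trans to the C8 side chain and brings in C14 at the alcohol oxidation level.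

Step 5
Reactants: 6 (3R,5R)-3-{[(4-methoxybenzyl)oxy]methyl}-5-{[(triethylsilyl)oxy]methyl}dihydrofuran-2(3H)-one
Product: 7 1-{(2R,4R)-4-hydroxy-1-[(4-methoxybenzyl)oxy]-5-[(triethylsilyl)oxy]pentan-2-yl}cyclopropan-1-ol
Conditions: EtMgBr (3.5 equiv, slow addition), Ti(OiPr)4 (0.5 equiv), THF, 0 °C to rt; sat. NH4Cl
Reagents that add atoms: ethylmagnesium bromide, CC[Mg]Br
Why: Kulinkovich cyclopropanation: the titanacyclopropane formed from EtMgBr and Ti(OiPr)4 adds twice to the lactone carbonyl (C1), giving the cyclopropanol (C1–C3) and releasing the C8 hydroxyl; ethers and silyl ethers are inert and no stereocentre is touched.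

Step 6
Reactants: 7 1-{(2R,4R)-4-hydroxy-1-[(4-methoxybenzyl)oxy]-5-[(triethylsilyl)oxy]pentan-2-yl}cyclopropan-1-ol
Product: 9 (2R,4R)-2-[(tert-butyldimethylsilyl)oxy]-5-[(4-methoxybenzyl)oxy]-1-[(triethylsilyl)oxy]-4-{1-[(triethylsilyl)oxy]cyclopropyl}pentane, via mono-TBS ether 8 (not isolated)
Conditions: TBSCl, imidazole, DMF, rt; then TESCl, DMAP, rt
Reagents that add atoms: tert-butyldimethylsilyl chloride, CC(C)(C)[Si](C)(C)Cl; chlorotriethylsilane, CC[Si](Cl)(CC)CC
Why: Stepwise silylation in one flask: TBSCl/imidazole reacts only at the secondary C8 hydroxyl, and the smaller TESCl with DMAP then caps the tertiary cyclopropanol, which must stay masked against oxidants and bases until step 14.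

Step 7
Reactants: 9 (2R,4R)-2-[(tert-butyldimethylsilyl)oxy]-5-[(4-methoxybenzyl)oxy]-1-[(triethylsilyl)oxy]-4-{1-[(triethylsilyl)oxy]cyclopropyl}pentane
Product: 10 (2R,4R)-2-[(tert-butyldimethylsilyl)oxy]-5-[(4-methoxybenzyl)oxy]-4-{1-[(triethylsilyl)oxy]cyclopropyl}pentanal
Conditions: (COCl)2, DMSO, CH2Cl2, −78 to −40 °C; then Et3N, −78 to 0 °C
Reagents that add atoms: none
Why: Swern oxidation applied directly to a primary triethylsilyl ether (oxidative desilylation by the chlorosulfonium salt), a known selective process that leaves the secondary TBS and tertiary TES ethers untouched; amine addition at −78 °C limits epimerisation of the α-silyloxy aldehyde.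

Step 8
Reactants: 11 methyl 3-hydroxypropanoate
Product: 12 methyl 3-[(triisopropylsilyl)oxy]propanoate
Conditions: TIPSCl, imidazole, DMF, rt
Reagents that add atoms: chlorotriisopropylsilane, CC(C)[Si](Cl)(C(C)C)C(C)C
Why: Standard silylation; the TIPS ether is chosen to survive the acidic conditions of steps 13 and 14, under which the cyclopropyl TES ether is removed.

Step 9
Reactants: 10 (2R,4R)-2-[(tert-butyldimethylsilyl)oxy]-5-[(4-methoxybenzyl)oxy]-4-{1-[(triethylsilyl)oxy]cyclopropyl}pentanal; 12 methyl 3-[(triisopropylsilyl)oxy]propanoate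
Product: 13 methyl (4R,6R)-4-[(tert-butyldimethylsilyl)oxy]-3-hydroxy-7-[(4-methoxybenzyl)oxy]-6-{1-[(triethylsilyl)oxy]cyclopropyl}-2-{[(triisopropylsilyl)oxy]methyl}heptanoate (mixture at C2 and C3 of the heptanoate)
Conditions: 12, LiN(i-Pr)2, THF, −78 °C; then 10, −78 °C; AcOH quench at −78 °C
Reagents that add atoms: none
Why: Aldol addition of an ester lithium enolate forms the C7–C11 bond; the enolate is kept at −78 °C to avoid loss of silanolate, and the new centres at C7 and C11 are not controlled because both become sp2 in steps 10 and 11.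

Step 10
Reactants: 13 methyl (4R,6R)-4-[(tert-butyldimethylsilyl)oxy]-3-hydroxy-7-[(4-methoxybenzyl)oxy]-6-{1-[(triethylsilyl)oxy]cyclopropyl}-2-{[(triisopropylsilyl)oxy]methyl}heptanoate
Product: 14 methyl (4R,6R)-4-[(tert-butyldimethylsilyl)oxy]-7-[(4-methoxybenzyl)oxy]-3-oxo-6-{1-[(triethylsilyl)oxy]cyclopropyl}-2-{[(triisopropylsilyl)oxy]methyl}heptanoate
Conditions: Dess–Martin periodinane, NaHCO3, CH2Cl2, 0 °C to rt
Reagents that add atoms: none
Why: Dess–Martin oxidation of the β-hydroxy ester to the β-keto ester under buffered, non-basic conditions that avoid β-elimination of the silyloxy group and epimerisation at C8.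

Step 11
Reactants: 14 methyl (4R,6R)-4-[(tert-butyldimethylsilyl)oxy]-7-[(4-methoxybenzyl)oxy]-3-oxo-6-{1-[(triethylsilyl)oxy]cyclopropyl}-2-{[(triisopropylsilyl)oxy]methyl}heptanoate
Product: 15 methyl (2Z,4R,6R)-4-[(tert-butyldimethylsilyl)oxy]-7-[(4-methoxybenzyl)oxy]-6-{1-[(triethylsilyl)oxy]cyclopropyl}-3-{[(trifluoromethyl)sulfonyl]oxy}-2-{[(triisopropylsilyl)oxy]methyl}hept-2-enoate
Conditions: NaH, THF, 0 °C; then PhNTf2, 0 °C to rt
Reagents that add atoms: N-phenylbis(trifluoromethanesulfonimide), O=S(=O)(N(c1ccccc1)S(=O)(=O)C(F)(F)F)C(F)(F)F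
Why: O-Triflation of the sodium enolate of a β-keto ester; the sodium chelate between enolate oxygen and ester carbonyl fixes the geometry so that the triflate on C7 is cis to the ester (Z), and only the doubly activated C11–H is removed, so C8 is not epimerised.

Step 12
Reactants: 15 methyl (2Z,4R,6R)-4-[(tert-butyldimethylsilyl)oxy]-7-[(4-methoxybenzyl)oxy]-6-{1-[(triethylsilyl)oxy]cyclopropyl}-3-{[(trifluoromethyl)sulfonyl]oxy}-2-{[(triisopropylsilyl)oxy]methyl}hept-2-enoate; 16 tributyl(prop-1-yn-1-yl)stannane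
Product: 17 methyl (2Z,4R,6R)-3-(but-2-ynoyl)-4-[(tert-butyldimethylsilyl)oxy]-7-[(4-methoxybenzyl)oxy]-6-{1-[(triethylsilyl)oxy]cyclopropyl}-2-{[(triisopropylsilyl)oxy]methyl}hept-2-enoate
Conditions: Pd(PPh3)4 (10 mol%), LiCl, CO (3 atm), THF, 55 °C, slow addition of 16
Reagents that add atoms: carbon monoxide, [C-]#[O+]
Why: Carbonylative Stille coupling: oxidative addition of zerovalent palladium to the enol triflate, CO insertion and alkynyl transfer from tin give the ynone with retention of alkene geometry, which places the new C6 carbonyl cis to the C12 ester; CO pressure and slow addition of 16 suppress direct alkynylation.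

Step 13
Reactants: 17 methyl (2Z,4R,6R)-3-(but-2-ynoyl)-4-[(tert-butyldimethylsilyl)oxy]-7-[(4-methoxybenzyl)oxy]-6-{1-[(triethylsilyl)oxy]cyclopropyl}-2-{[(triisopropylsilyl)oxy]methyl}hept-2-enoate
Product: 18 methyl (2Z,4R,6R)-4-[(tert-butyldimethylsilyl)oxy]-3-[(Z)-3-iodobut-2-enoyl]-7-[(4-methoxybenzyl)oxy]-6-{1-[(triethylsilyl)oxy]cyclopropyl}-2-{[(triisopropylsilyl)oxy]methyl}hept-2-enoate
Conditions: NaI, AcOH (10 equiv), MeCN, 0 °C to rt
Reagents that add atoms: sodium iodide, [Na+].[I-]
Why: Conjugate hydroiodination of an ynone (iodide addition, then protonation of the allenolate anti to iodine) gives kinetically the Z-β-iodoenone with iodine on C4 cis to C6; the tetrasubstituted enoate is not an acceptor and the silyl ethers should tolerate dilute acetic acid at room temperature.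

Step 14
Reactants: 18 methyl (2Z,4R,6R)-4-[(tert-butyldimethylsilyl)oxy]-3-[(Z)-3-iodobut-2-enoyl]-7-[(4-methoxybenzyl)oxy]-6-{1-[(triethylsilyl)oxy]cyclopropyl}-2-{[(triisopropylsilyl)oxy]methyl}hept-2-enoate
Product: 21 (5S)-4-{(1R,3R)-1-[(tert-butyldimethylsilyl)oxy]-3-(1-hydroxycyclopropyl)-4-[(4-methoxybenzyl)oxy]butyl}-5-[(1Z)-2-iodoprop-1-en-1-yl]-3-{[(triisopropylsilyl)oxy]methyl}furan-2(5H)-one, via hydroxy ester 19 (not isolated), via TES-protected butenolide 20 (not isolated)
Conditions: (R)-Me-CBS (0.3 equiv), BH3·SMe2, THF, −40 °C; MeOH; then PPTS, MeOH, rt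
Reagents that add atoms: none
Why: Corey–Bakshi–Shibata reduction: the (R)-oxazaborolidine should deliver hydride to the ketone face that gives the (6S) alcohol 19, with the fully substituted alkenyl carbon C7 as the large group and the iodoalkenyl CH as the small one; the alcohol, held cis to the ester, lactonises to the butenolide, and PPTS in methanol then removes only the triethylsilyl ether from the cyclopropanol.

Step 15
Reactants: 21 (5S)-4-{(1R,3R)-1-[(tert-butyldimethylsilyl)oxy]-3-(1-hydroxycyclopropyl)-4-[(4-methoxybenzyl)oxy]butyl}-5-[(1Z)-2-iodoprop-1-en-1-yl]-3-{[(triisopropylsilyl)oxy]methyl}furan-2(5H)-one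
Product: 22 (4Z,6S,8R,10R)-8-[(tert-butyldimethylsilyl)oxy]-14-[(4-methoxybenzyl)oxy]-1-oxo-13-[(triisopropylsilyl)oxy]germacra-4,7(11)-dien-12,6-olide
Conditions: Pd(OAc)2 (15 mol%), XPhos (30 mol%), K3PO4 (3 equiv), toluene, 70 °C; 21 added by syringe pump over 12 h (final 1 mM)
Reagents that add atoms: none
Why: Proposed new method: zerovalent palladium (formed from Pd(OAc)2 and XPhos) should insert into the C4–I bond of 21 with retention of the Z geometry, the cyclopropanol should replace iodide on divalent palladium with the help of K3PO4, strain-driven β-carbon elimination of the palladium cyclopropoxide should give the C3-palladated homoenolate of the C1 ketone, and C–C reductive elimination then forms C3–C4. The closest known reaction type is the intermolecular palladium-catalysed ring-opening cross-coupling of cyclopropanols with aryl and alkenyl halides; its use to close a ring onto an alkenyl iodide is new. The ten-membered carbocycle closes by sp3–sp2 reductive elimination from an eleven-membered palladacycle. No stereocentre is formed: C6, C8 and C10 are spectators and the olefin geometry is that of the iodide. The two ring C–C bonds of the cyclopropanol are equivalent, so only one homoenolate can arise. The step needs reductive elimination to outrun β-hydride elimination (to the vinyl ketone) and intermolecular coupling: the bulky electron-rich biarylphosphine speeds reductive elimination, slow addition keeps 21 dilute, and the C6 and C8 arms held on the planar butenolide bring C3 and C4 together. K3PO4 in toluene is chosen as the mildest base that still forms the palladium alkoxide, because the C6 hydrogen is allylic and γ to the lactone carbonyl.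

Step 16
Reactants: 22 (4Z,6S,8R,10R)-8-[(tert-butyldimethylsilyl)oxy]-14-[(4-methoxybenzyl)oxy]-1-oxo-13-[(triisopropylsilyl)oxy]germacra-4,7(11)-dien-12,6-olide
Product: 23 (4Z,6S,8R,10R)-8,13-dihydroxy-14-[(4-methoxybenzyl)oxy]-1-oxogermacra-4,7(11)-dien-12,6-olide
Conditions: HF·pyridine, pyridine, THF, 0 °C to rt
Reagents that add atoms: none
Why: Fluoride cleavage of both silyl ethers under buffered conditions; the PMB ether, the β-alkoxy ketone and the butenolide are stable, and the C8 alcohol cannot translactonise because it is trans to C12 across C7=C11.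

Step 17
Reactants: 23 (4Z,6S,8R,10R)-8,13-dihydroxy-14-[(4-methoxybenzyl)oxy]-1-oxogermacra-4,7(11)-dien-12,6-olide
Product: 24 (4Z,6S,8R,10R)-13-acetoxy-8-hydroxy-14-[(4-methoxybenzyl)oxy]-1-oxogermacra-4,7(11)-dien-12,6-olide
Conditions: AcCl (1.05 equiv), 2,4,6-collidine, CH2Cl2, −78 °C
Reagents that add atoms: acetyl chloride, CC(=O)Cl
Why: Selective acylation of the primary allylic C13 alcohol over the hindered secondary C8 alcohol with acetyl chloride and collidine at low temperature.

Step 18
Reactants: 24 (4Z,6S,8R,10R)-13-acetoxy-8-hydroxy-14-[(4-methoxybenzyl)oxy]-1-oxogermacra-4,7(11)-dien-12,6-olide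
Product: 25 (4S,5R,6R,8R,10R)-13-acetoxy-4,5-epoxy-8-hydroxy-14-[(4-methoxybenzyl)oxy]-1-oxogermacr-7(11)-en-12,6-olide
Conditions: VO(acac)2 (10 mol%), t-BuOOH, CH2Cl2, 0 °C to rt
Reagents that add atoms: tert-butyl hydroperoxide, CC(C)(C)OO
Why: Hydroxyl-directed vanadium-catalysed epoxidation: the vanadate ester of the C8 alcohol delivers oxygen to the electron-rich Z C4=C5 bond, and the electron-poor C7=C11 bond is not attacked. Allylic strain keeps H6 eclipsed toward C3 and H8 eclipsed toward C13, which places O8 above the olefin face syn to C7, the face on which 29 carries the epoxide oxygen, so the cis-(4S,5R) epoxide should result.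

Step 19
Reactants: 25 (4S,5R,6R,8R,10R)-13-acetoxy-4,5-epoxy-8-hydroxy-14-[(4-methoxybenzyl)oxy]-1-oxogermacr-7(11)-en-12,6-olide
Product: 26 (4S,5R,6R,8R,10R)-13-acetoxy-4,5-epoxy-14-[(4-methoxybenzyl)oxy]-8-(methacryloyloxy)-1-oxogermacr-7(11)-en-12,6-olide
Conditions: methacrylic anhydride, Et3N, DMAP (0.2 equiv), CH2Cl2, 0 °C to rt
Reagents that add atoms: methacrylic anhydride, CC(=C)C(=O)OC(=O)C(C)=C
Why: DMAP-catalysed esterification of the secondary C8 alcohol; the non-acidic conditions keep the trisubstituted epoxide intact.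

Step 20
Reactants: 26 (4S,5R,6R,8R,10R)-13-acetoxy-4,5-epoxy-14-[(4-methoxybenzyl)oxy]-8-(methacryloyloxy)-1-oxogermacr-7(11)-en-12,6-olide
Product: 27 (4S,5R,6R,8R,10R)-13-acetoxy-4,5-epoxy-14-hydroxy-8-(methacryloyloxy)-1-oxogermacr-7(11)-en-12,6-olide
Conditions: DDQ, CH2Cl2/pH 7 buffer, 0 °C
Reagents that add atoms: none
Why: Oxidative cleavage of the PMB ether by DDQ (benzylic hydride abstraction, then hydrolysis of the oxocarbenium ion) in a buffered two-phase medium; no other electron-rich arene is present.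

Step 21
Reactants: 27 (4S,5R,6R,8R,10R)-13-acetoxy-4,5-epoxy-14-hydroxy-8-(methacryloyloxy)-1-oxogermacr-7(11)-en-12,6-olide
Product: 29 (4S,5R,6R,8R)-13-acetoxy-4,5-epoxy-8-(methacryloyloxy)-1-oxogermacra-7(11),10(14)-dien-12,6-olide (CNP0266914.1), via C14 mesylate 28 (not isolated)
Conditions: MsCl, Et3N (4 equiv), CH2Cl2, −20 to 0 °C
Reagents that add atoms: none
Why: Mesylation of the β-hydroxy ketone followed by E1cB elimination with the same amine gives the α-methylene ketone; this is run last because the enone is the most electrophilic group in the molecule, and the mild amine avoids deprotonation at C6.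

## Compound list

1 | (R)-5-(hydroxymethyl)dihydrofuran-2(3H)-one | OC[C@H]1CCC(=O)O1 | starting material
2 | (R)-5-{[(triethylsilyl)oxy]methyl}dihydrofuran-2(3H)-one | CC[Si](CC)(CC)OC[C@H]1CCC(=O)O1 | intermediate
3 | 4-methoxybenzyl alcohol | COc1ccc(CO)cc1 | starting material
4 | 4-methoxybenzyl (methylsulfanyl)methyl ether | COc1ccc(COCSC)cc1 | intermediate
5 | 4-methoxybenzyl chloromethyl ether | COc1ccc(COCCl)cc1 | intermediate
6 | (3R,5R)-3-{[(4-methoxybenzyl)oxy]methyl}-5-{[(triethylsilyl)oxy]methyl}dihydrofuran-2(3H)-one (3,5-trans) | O=C1O[C@@H](CO[Si](CC)(CC)CC)C[C@@H]1COCc2ccc(OC)cc2 | intermediate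
7 | 1-{(2R,4R)-4-hydroxy-1-[(4-methoxybenzyl)oxy]-5-[(triethylsilyl)oxy]pentan-2-yl}cyclopropan-1-ol | OC1(CC1)[C@@H](COCc2ccc(OC)cc2)C[C@@H](O)CO[Si](CC)(CC)CC | intermediate
8 | 1-{(2R,4R)-4-[(tert-butyldimethylsilyl)oxy]-1-[(4-methoxybenzyl)oxy]-5-[(triethylsilyl)oxy]pentan-2-yl}cyclopropan-1-ol (not isolated) | OC1(CC1)[C@@H](COCc2ccc(OC)cc2)C[C@@H](O[Si](C)(C)C(C)(C)C)CO[Si](CC)(CC)CC | intermediate
9 | (2R,4R)-2-[(tert-butyldimethylsilyl)oxy]-5-[(4-methoxybenzyl)oxy]-1-[(triethylsilyl)oxy]-4-{1-[(triethylsilyl)oxy]cyclopropyl}pentane | CC[Si](CC)(CC)OC1(CC1)[C@@H](COCc2ccc(OC)cc2)C[C@@H](O[Si](C)(C)C(C)(C)C)CO[Si](CC)(CC)CC | intermediate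
10 | (2R,4R)-2-[(tert-butyldimethylsilyl)oxy]-5-[(4-methoxybenzyl)oxy]-4-{1-[(triethylsilyl)oxy]cyclopropyl}pentanal | CC[Si](CC)(CC)OC1(CC1)[C@@H](COCc2ccc(OC)cc2)C[C@@H](O[Si](C)(C)C(C)(C)C)C=O | intermediate
11 | methyl 3-hydroxypropanoate | COC(=O)CCO | starting material
12 | methyl 3-[(triisopropylsilyl)oxy]propanoate | COC(=O)CCO[Si](C(C)C)(C(C)C)C(C)C | intermediate
13 | methyl (4R,6R)-4-[(tert-butyldimethylsilyl)oxy]-3-hydroxy-7-[(4-methoxybenzyl)oxy]-6-{1-[(triethylsilyl)oxy]cyclopropyl}-2-{[(triisopropylsilyl)oxy]methyl}heptanoate (mixture at C2 and C3) | CC[Si](CC)(CC)OC1(CC1)[C@@H](COCc2ccc(OC)cc2)C[C@@H](O[Si](C)(C)C(C)(C)C)C(O)C(CO[Si](C(C)C)(C(C)C)C(C)C)C(=O)OC | intermediate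
14 | methyl (4R,6R)-4-[(tert-butyldimethylsilyl)oxy]-7-[(4-methoxybenzyl)oxy]-3-oxo-6-{1-[(triethylsilyl)oxy]cyclopropyl}-2-{[(triisopropylsilyl)oxy]methyl}heptanoate (C2 epimers) | CC[Si](CC)(CC)OC1(CC1)[C@@H](COCc2ccc(OC)cc2)C[C@@H](O[Si](C)(C)C(C)(C)C)C(=O)C(CO[Si](C(C)C)(C(C)C)C(C)C)C(=O)OC | intermediate
15 | methyl (2Z,4R,6R)-4-[(tert-butyldimethylsilyl)oxy]-7-[(4-methoxybenzyl)oxy]-6-{1-[(triethylsilyl)oxy]cyclopropyl}-3-{[(trifluoromethyl)sulfonyl]oxy}-2-{[(triisopropylsilyl)oxy]methyl}hept-2-enoate | CC[Si](CC)(CC)OC1(CC1)[C@@H](COCc2ccc(OC)cc2)C[C@@H](O[Si](C)(C)C(C)(C)C)/C(OS(=O)(=O)C(F)(F)F)=C(\CO[Si](C(C)C)(C(C)C)C(C)C)C(=O)OC | intermediate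
16 | tributyl(prop-1-yn-1-yl)stannane | CC#C[Sn](CCCC)(CCCC)CCCC | starting material
17 | methyl (2Z,4R,6R)-3-(but-2-ynoyl)-4-[(tert-butyldimethylsilyl)oxy]-7-[(4-methoxybenzyl)oxy]-6-{1-[(triethylsilyl)oxy]cyclopropyl}-2-{[(triisopropylsilyl)oxy]methyl}hept-2-enoate | CC[Si](CC)(CC)OC1(CC1)[C@@H](COCc2ccc(OC)cc2)C[C@@H](O[Si](C)(C)C(C)(C)C)/C(C(=O)C#CC)=C(\CO[Si](C(C)C)(C(C)C)C(C)C)C(=O)OC | intermediate
18 | methyl (2Z,4R,6R)-4-[(tert-butyldimethylsilyl)oxy]-3-[(Z)-3-iodobut-2-enoyl]-7-[(4-methoxybenzyl)oxy]-6-{1-[(triethylsilyl)oxy]cyclopropyl}-2-{[(triisopropylsilyl)oxy]methyl}hept-2-enoate | CC[Si](CC)(CC)OC1(CC1)[C@@H](COCc2ccc(OC)cc2)C[C@@H](O[Si](C)(C)C(C)(C)C)/C(C(=O)/C=C(/C)I)=C(\CO[Si](C(C)C)(C(C)C)C(C)C)C(=O)OC | intermediate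
19 | methyl (4R,6R)-4-[(tert-butyldimethylsilyl)oxy]-3-[(1S,2Z)-1-hydroxy-3-iodobut-2-en-1-yl]-7-[(4-methoxybenzyl)oxy]-6-{1-[(triethylsilyl)oxy]cyclopropyl}-2-{[(triisopropylsilyl)oxy]methyl}hept-2-enoate, carbinol carbon cis to the ester (not isolated) | CC[Si](CC)(CC)OC1(CC1)[C@@H](COCc2ccc(OC)cc2)C[C@@H](O[Si](C)(C)C(C)(C)C)/C([C@@H](O)/C=C(/C)I)=C(\CO[Si](C(C)C)(C(C)C)C(C)C)C(=O)OC | intermediate
20 | (5S)-4-{(1R,3R)-1-[(tert-butyldimethylsilyl)oxy]-4-[(4-methoxybenzyl)oxy]-3-{1-[(triethylsilyl)oxy]cyclopropyl}butyl}-5-[(1Z)-2-iodoprop-1-en-1-yl]-3-{[(triisopropylsilyl)oxy]methyl}furan-2(5H)-one (not isolated) | CC[Si](CC)(CC)OC1(CC1)[C@@H](COCc2ccc(OC)cc2)C[C@@H](O[Si](C)(C)C(C)(C)C)C3=C(CO[Si](C(C)C)(C(C)C)C(C)C)C(=O)O[C@H]3/C=C(/C)I | intermediate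
21 | (5S)-4-{(1R,3R)-1-[(tert-butyldimethylsilyl)oxy]-3-(1-hydroxycyclopropyl)-4-[(4-methoxybenzyl)oxy]butyl}-5-[(1Z)-2-iodoprop-1-en-1-yl]-3-{[(triisopropylsilyl)oxy]methyl}furan-2(5H)-one | OC1(CC1)[C@@H](COCc2ccc(OC)cc2)C[C@@H](O[Si](C)(C)C(C)(C)C)C3=C(CO[Si](C(C)C)(C(C)C)C(C)C)C(=O)O[C@H]3/C=C(/C)I | intermediate
22 | (4Z,6S,8R,10R)-8-[(tert-butyldimethylsilyl)oxy]-14-[(4-methoxybenzyl)oxy]-1-oxo-13-[(triisopropylsilyl)oxy]germacra-4,7(11)-dien-12,6-olide | CC(C)(C)[Si](C)(C)O[C@@H]1C[C@H](COCc3ccc(OC)cc3)C(=O)CC/C(C)=C\[C@@H]2OC(=O)C(CO[Si](C(C)C)(C(C)C)C(C)C)=C21 | intermediate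
23 | (4Z,6S,8R,10R)-8,13-dihydroxy-14-[(4-methoxybenzyl)oxy]-1-oxogermacra-4,7(11)-dien-12,6-olide | O[C@@H]1C[C@H](COCc3ccc(OC)cc3)C(=O)CC/C(C)=C\[C@@H]2OC(=O)C(CO)=C21 | intermediate
24 | (4Z,6S,8R,10R)-13-acetoxy-8-hydroxy-14-[(4-methoxybenzyl)oxy]-1-oxogermacra-4,7(11)-dien-12,6-olide | O[C@@H]1C[C@H](COCc3ccc(OC)cc3)C(=O)CC/C(C)=C\[C@@H]2OC(=O)C(COC(C)=O)=C21 | intermediate
25 | (4S,5R,6R,8R,10R)-13-acetoxy-4,5-epoxy-8-hydroxy-14-[(4-methoxybenzyl)oxy]-1-oxogermacr-7(11)-en-12,6-olide | O[C@@H]1C[C@H](COCc3ccc(OC)cc3)C(=O)CC[C@]2(C)O[C@@H]2[C@@H]2OC(=O)C(COC(C)=O)=C21 | intermediate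
26 | (4S,5R,6R,8R,10R)-13-acetoxy-4,5-epoxy-14-[(4-methoxybenzyl)oxy]-8-(methacryloyloxy)-1-oxogermacr-7(11)-en-12,6-olide | C=C(C)C(=O)O[C@@H]1C[C@H](COCc3ccc(OC)cc3)C(=O)CC[C@]2(C)O[C@@H]2[C@@H]2OC(=O)C(COC(C)=O)=C21 | intermediate
27 | (4S,5R,6R,8R,10R)-13-acetoxy-4,5-epoxy-14-hydroxy-8-(methacryloyloxy)-1-oxogermacr-7(11)-en-12,6-olide | C=C(C)C(=O)O[C@@H]1C[C@H](CO)C(=O)CC[C@]2(C)O[C@@H]2[C@@H]2OC(=O)C(COC(C)=O)=C21 | intermediate
28 | (4S,5R,6R,8R,10R)-13-acetoxy-4,5-epoxy-14-[(methylsulfonyl)oxy]-8-(methacryloyloxy)-1-oxogermacr-7(11)-en-12,6-olide (not isolated) | C=C(C)C(=O)O[C@@H]1C[C@H](COS(C)(=O)=O)C(=O)CC[C@]2(C)O[C@@H]2[C@@H]2OC(=O)C(COC(C)=O)=C21 | intermediate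
29 | (4S,5R,6R,8R)-13-acetoxy-4,5-epoxy-8-(methacryloyloxy)-1-oxogermacra-7(11),10(14)-dien-12,6-olide (CNP0266914.1) | C=C(C)C(=O)O[C@@H]1CC(=C)C(=O)CC[C@]2(C)O[C@@H]2[C@@H]2OC(=O)C(COC(C)=O)=C21 | target

## Step count and least certain steps

Total: 21 steps. Longest linear sequence: 19 steps (3 to 29 through steps 2–7 and 9–21). Step 1 prepares lactone 2 and step 8 prepares ester 12; each enters the main line directly, in steps 4 and 9.

**Step 15 (key step).** β-Hydride elimination from the C3-palladated homoenolate may outrun reductive elimination, because the strain of the forming ten-membered ring slows the latter. Intermolecular coupling and base-induced deprotonation at C6 (epimerisation or vinylogous loss of iodide) may also compete.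

Fallback, from 21 back to 22, by a B-alkyl Suzuki–Miyaura macrocyclisation that forms the same C3–C4 bond by known chemistry: the cyclopropanol of 21 is opened with N-bromosuccinimide to the β-bromo ketone F1, which loses HBr with Et3N to give the vinyl ketone F2. Luche reduction (NaBH4, CeCl3·7H2O) gives the allylic alcohol F3 (C1 epimers), which is protected as the triethylsilyl ether F4 (TESCl, imidazole). Hydroboration of the terminal alkene with 9-BBN gives the B-alkylborane F5, which is closed onto the alkenyl iodide (Pd(dppf)Cl2, AsPh3, Cs2CO3, aqueous DMF/THF, high dilution) to the macrocyclic silyl ether F6. PPTS in methanol frees the C1 alcohol F7, and Dess–Martin oxidation gives ketone 22.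

**Step 14.** Facial selectivity in the ketone reduction may be poor, because both groups flanking the C6 ketone are alkenyl and the C8 centre may oppose the catalyst. Z-to-E isomerisation of the iodoenone is a second risk.

Fallback, from 17 back to 20 (and on to 21 by the acidic methanol treatment of step 14): C6 is set at the ynone stage, where the alkyne is a clearly small group. Transfer hydrogenation of 17 with the enantiomer of RuCl(TsDPEN)(p-cymene) that gives the (6S) alcohol, in HCO2H/Et3N, gives the propargylic hydroxy ester F8, which lactonises to the propynyl butenolide F9. Trans-hydrosilylation with BnMe2SiH and [Cp*Ru(MeCN)3]PF6 places silicon on C4 and gives the Z-vinylsilane F10. Iododesilylation with N-iodosuccinimide in hexafluoroisopropanol at 0 °C proceeds with retention and gives 20.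

**Step 18.** Oxygen may be delivered to the wrong olefin face, or not directed at all, if O8 is tied up as a transannular hemiketal with the C1 ketone. Oxidation of the allylic C8 alcohol may compete.

Fallback, from 24 back to 26, by a halohydrin route that reaches the face opposite to direct attack: alcohol 24 is first esterified with methacrylic anhydride to the methacrylate F11. N-Bromosuccinimide in aqueous DME forms the bromonium ion on the olefin face remote from the C8 ester, and water opens it at the tertiary carbon C4 from the other face, giving bromohydrin F12. Ag2O in CH2Cl2 closes the epoxide with inversion at C5, giving 26.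

**Step 12.** The alkynyl group may be transferred before CO insertion, giving the enyne, and oxidative addition at the hindered tetrasubstituted triflate may be slow.

Fallback, from 15 back to 17: aminocarbonylation of 15 (Pd(OAc)2, Xantphos, CO, MeNHOMe·HCl, Et3N) gives the Weinreb amide F13, and addition of MeC≡CMgBr at −40 °C gives ynone 17.

## Further compounds

F1 | step 15 | β-bromo ketone from 21 (C1 ketone, C3 bromide) | BrCCC(=O)[C@@H](COCc2ccc(OC)cc2)C[C@@H](O[Si](C)(C)C(C)(C)C)C3=C(CO[Si](C(C)C)(C(C)C)C(C)C)C(=O)O[C@H]3/C=C(/C)I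
F2 | step 15 | vinyl ketone (C1 ketone, C2=C3) | C=CC(=O)[C@@H](COCc2ccc(OC)cc2)C[C@@H](O[Si](C)(C)C(C)(C)C)C3=C(CO[Si](C(C)C)(C(C)C)C(C)C)C(=O)O[C@H]3/C=C(/C)I
F3 | step 15 | allylic alcohol (C1 epimers) | C=CC(O)[C@@H](COCc2ccc(OC)cc2)C[C@@H](O[Si](C)(C)C(C)(C)C)C3=C(CO[Si](C(C)C)(C(C)C)C(C)C)C(=O)O[C@H]3/C=C(/C)I
F4 | step 15 | C1 triethylsilyl ether of F3 | C=CC(O[Si](CC)(CC)CC)[C@@H](COCc2ccc(OC)cc2)C[C@@H](O[Si](C)(C)C(C)(C)C)C3=C(CO[Si](C(C)C)(C(C)C)C(C)C)C(=O)O[C@H]3/C=C(/C)I
F5 | step 15 | C3 B-alkyl-9-borabicyclo[3.3.1]nonane from F4 | CC[Si](CC)(CC)OC(CCB1C2CCCC1CCC2)[C@@H](COCc3ccc(OC)cc3)C[C@@H](O[Si](C)(C)C(C)(C)C)C4=C(CO[Si](C(C)C)(C(C)C)C(C)C)C(=O)O[C@H]4/C=C(/C)I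
F6 | step 15 | macrocyclic C1 triethylsilyl ether (4Z,6S,8R,10R) | CC(C)(C)[Si](C)(C)O[C@@H]1C[C@H](COCc3ccc(OC)cc3)C(O[Si](CC)(CC)CC)CC/C(C)=C\[C@@H]2OC(=O)C(CO[Si](C(C)C)(C(C)C)C(C)C)=C21
F7 | step 15 | macrocyclic C1 alcohol (4Z,6S,8R,10R) | CC(C)(C)[Si](C)(C)O[C@@H]1C[C@H](COCc3ccc(OC)cc3)C(O)CC/C(C)=C\[C@@H]2OC(=O)C(CO[Si](C(C)C)(C(C)C)C(C)C)=C21
F8 | step 14 | propargylic hydroxy ester (C6 configured as in 19) | CC[Si](CC)(CC)OC1(CC1)[C@@H](COCc2ccc(OC)cc2)C[C@@H](O[Si](C)(C)C(C)(C)C)/C([C@@H](O)C#CC)=C(\CO[Si](C(C)C)(C(C)C)C(C)C)C(=O)OC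
F9 | step 14 | 5-(prop-1-yn-1-yl) butenolide (C6 configured as in 20) | CC[Si](CC)(CC)OC1(CC1)[C@@H](COCc2ccc(OC)cc2)C[C@@H](O[Si](C)(C)C(C)(C)C)C3=C(CO[Si](C(C)C)(C(C)C)C(C)C)C(=O)O[C@H]3C#CC
F10 | step 14 | 5-[(Z)-2-(benzyldimethylsilyl)prop-1-en-1-yl] butenolide | CC[Si](CC)(CC)OC1(CC1)[C@@H](COCc2ccc(OC)cc2)C[C@@H](O[Si](C)(C)C(C)(C)C)C3=C(CO[Si](C(C)C)(C(C)C)C(C)C)C(=O)O[C@H]3/C=C(/C)[Si](C)(C)Cc4ccccc4
F11 | step 18 | (4Z,6S,8R,10R)-13-acetoxy-14-[(4-methoxybenzyl)oxy]-8-(methacryloyloxy)-1-oxogermacra-4,7(11)-dien-12,6-olide | C=C(C)C(=O)O[C@@H]1C[C@H](COCc3ccc(OC)cc3)C(=O)CC/C(C)=C\[C@@H]2OC(=O)C(COC(C)=O)=C21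
F12 | step 18 | 5-bromo-4-hydroxy bromohydrin of F11 (C4 hydroxyl and C5 bromide anti) | C=C(C)C(=O)O[C@@H]1C[C@H](COCc3ccc(OC)cc3)C(=O)CC[C@](C)(O)[C@@H](Br)[C@@H]2OC(=O)C(COC(C)=O)=C21
F13 | step 12 | Weinreb amide at C6 (amide cis to the methyl ester) | CC[Si](CC)(CC)OC1(CC1)[C@@H](COCc2ccc(OC)cc2)C[C@@H](O[Si](C)(C)C(C)(C)C)/C(C(=O)N(C)OC)=C(\CO[Si](C(C)C)(C(C)C)C(C)C)C(=O)OC
A1 | alternative 1 | 13-acetoxy-8-[(tert-butyldimethylsilyl)oxy]-1,1-(ethylenedioxy)-4-hydroxy-5-iodogermacra-7(11),10(14)-dien-12,6-olide | CC(C)(C)[Si](C)(C)O[C@@H]1CC(=C)C3(OCCO3)CC[C@](C)(O)[C@@H](I)[C@@H]2OC(=O)C(COC(C)=O)=C21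
A2 | alternative 1 | macrocyclic Z,Z-dienoic acid (C5=C6 and C7=C11, carboxyl cis to C6, free C4 alcohol) | CC(C)(C)[Si](C)(C)O[C@@H]1CC(=C)C2(OCCO2)CC[C@](C)(O)/C=C\C1=C(/C(O)=O)COC(C)=O
A3 | alternative 2 | (2Z,6E)-9-(dimethylphenylsilyl)-3,7-dimethylcyclodeca-2,6-dien-1-one | C[Si](C)(c1ccccc1)[C@@H]2C/C(C)=C/CC/C(C)=C\C(=O)C2
A4 | alternative 2 | trans-1-[(E)-2-(dimethylphenylsilyl)ethenyl]-3-methyl-6-(prop-1-en-2-yl)cyclohex-2-en-1-ol (relative configuration shown) | O[C@]1(/C=C/[Si](C)(C)c2ccccc2)C=C(C)CC[C@@H]1C(C)=C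
A5 | alternative 3 | cyclodec-4-yn-6-ol with the 3-[(4-methoxybenzyl)oxy]prop-1-en-2-yl branch on C7 (C8 silyl ether, C1 ketal, C10 methylene) | O[C@H]1C#CCCC3(OCCO3)C(=C)C[C@@H](O[Si](C)(C)C(C)(C)C)[C@@H]1C(=C)COCc2ccc(OC)cc2
A6 | alternative 3 | thirteen-membered propargylic allylic ether (oxygen bridging C6 and C13, C7=C11 olefin) | C1C#CCCC2(OCCO2)C(=C)C[C@@H](O[Si](C)(C)C(C)(C)C)/C=C(/COCc2ccc(OC)cc2)CO1
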